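Remark: lithium, sodium and boron enolates and the aryllithium are the metalated forms of the numbered compounds from which they arise; they are described in the Why lines and carry no number of their own. Both enantiomers of 4-benzyl-1,3-oxazolidin-2-one are taken as commercial.

## Analysis of the target

The target is a trans-3,4-dibenzyl oxolan-2-one (γ-butyrolactone). The benzyl group on lactone C3 is a guaiacyl ring whose C4 oxygen is the ether oxygen of an aryl glycerol unit. The benzyl group on lactone C4 is C5 of a 7-methoxy-2,3-dihydro-1-benzofuran carrying a guaiacyl ring on C2 and a hydroxymethyl group on C3.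

There are six stereocentres in three vicinal pairs: lactone C3/C4 (3R,4R, trans), dihydrobenzofuran C2/C3 (2S,3R, trans) and glycerol C1/C2 (1R,2S, erythro, which is anti when the chain is drawn as a zigzag). The pairs are separated by CH2–arene spacers, so none can relay its configuration to another and each needs its own source of absolute configuration.

The sensitive groups are two free phenols, each para to a benzylic C–O bond (the secondary glycerol alcohol and the O1–C2 bond of the dihydrobenzofuran). These bonds ionise in acid, open to quinone methides in base and can be hydrogenolysed. Lactone C3 is epimerisable. The difficulty is therefore remote stereocontrol combined with end-game conditions that spare three benzylic C–O bonds.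

The strategy rests on C2 of the dihydrobenzofuran. It is a benzylic ether carbon para to the oxygen of its own aryl ring, so the O1–C2 bond can be made through a quinone-methide-like cation whatever the configuration of the carbinol. Only C3 of that pair has to be set by a reagent.

## Retrosynthetic reasoning

**Protecting groups.** Target 38 is traced back to dibenzyl ether 37 and then to the fully protected lactone 36. The two phenols are benzyl ethers (they arrive with aldehyde 9) and the three alcohols are silyl ethers. The last two steps, fluoride and hydrogenolysis, involve neither acid nor strong base, which the benzylic C–O bonds require.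

**Lactone C3–CH2 bond.** Cutting the bond between lactone C3 and its benzylic CH2 divides 36 into lactone 24 and benzylic bromide 35, two halves of similar size. The forward reaction is an enolate alkylation on the face anti to the C4 substituent, which sets C3 trans to C4 with no further reagent control.

**Lactone C4–CH2 bond.** Lactone 24 is opened to hydroxy ester 23 and imide 22. Cutting the bond between the future C4 and its benzylic CH2 gives benzylic bromide 17 and succinyl imide 21, made from acid 18 and the (4R)-auxiliary 19. C4 is remote from the dihydrobenzofuran centres, so an auxiliary-controlled alkylation is used; the product 22 is a diastereomer that can be purified.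

**C5 carbon.** Bromide 17 comes from alcohol 16 and, through aldehyde 15, from aryl bromide 14. The bromine at C5 is inert through everything before it and is turned into the benzylic carbon by halogen–lithium exchange only after the ring is closed.

**O1–C2 bond (key disconnection).** Cutting O1–C2 of 14 gives phenol–benzylic alcohol 13. The forward reaction ionises the carbinol and lets the ortho phenol close the ring. This removes the need to control the carbinol centre and leaves C3 as the only stereocentre to install.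

**C2–C3 bond.** Phenol 13 is derived from allyl ether 12, diol 11 and aldol adduct 10. Cutting the bond between the carbinol carbon and the future C3 gives arylacetyl imide 8 and aldehyde 9. The boron aldol forms this bond and fixes the future C3 through the (4S)-auxiliary 6. The phenol is carried as an allyl ether so that it can be released without acid and 13 can be isolated before the acid step.

**Arylacetic acid.** Imide 8 comes from acid 5 (through anhydride 7) and auxiliary 6. Acid 5 is the one-carbon homologue of aldehyde 2, reached through enol ether 3 and aldehyde 4, and 2 is the allyl ether of commercial 1.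

**Aryl glycerol ether.** Bromide 35 comes from alcohol 34 and ester 33, so the aryl ester of 26 serves as the latent benzylic bromide. A syn aldol of an aryloxyacetyl imide gives the threo (syn) relationship, not the erythro one the target has. The aldol of 27 with 9 is therefore used to set the aryloxy-bearing carbon (adduct 28, diol 29, silyl ether 30), and the carbinol is then inverted (ester 31, alcohol 32). Imide 27 is the phenol alkylation product of 26 with bromoacetyl imide 25, which is made from auxiliary 19.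

## Alternatives that were turned down

**Alternative 1:** 
- **Disconnection and key step:** Both exocyclic C–C bonds on lactone C3 and C4 are cut at once. The lithiated dithiane A2 adds to C4 of the chiral butenolide A3 anti to the menthyloxy group, and the resulting enolate is trapped at C3 by bromide 35, giving A1 in one pot.
- **For:** Three components, two C–C bonds and both lactone stereocentres are set in one operation, relayed from the acetal carbon. On the lactone this is clearly more convergent than the four steps (14, 15, 16, 27) used here.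
- **Against:** A1 still has to lose the dithiane (Raney Ni) and the menthyloxy acetal (reduction and relactonisation). Desulfurisation in the presence of two benzyl ethers, the benzylic O1–C2 bond and a benzylic silyl ether invites hydrogenolysis. The hindered anion of A2 has to add to A3 and then be alkylated by a large electrophile. A2 itself must be made from an aldehyde like 15, so the alternative leaves the formation of the dihydrobenzofuran unsolved.
- **Comparison:** The chosen route pays more steps on the lactone. In return it needs no late sulfur removal, each lactone centre is set in a separate, purifiable step, and the hardest pair (C2/C3) is handled by a stereoconvergent closure.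

**Alternative 2:** 
- **Disconnection and key step:** The C3–C3a bond of the dihydrobenzofuran is cut. Oxidation of flavanone A5 at C3 with PhI(OAc)2/H2SO4 in HC(OMe)3 (or Tl(NO3)3) triggers a shift of the fused aryl carbon from C4 to C3 and contracts the pyranone to the trans ester A4.
- **For:** A5 is two steps (condensation and oxa-Michael closure) from simple aromatic carbonyl compounds. The contraction is trans-selective and the ester is the hydroxymethyl group at the right oxidation level. It would reach the dihydrobenzofuran in about half the ten steps used here.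
- **Against:** All absolute configuration has to come from an enantioenriched A5. Its C2 is a benzylic ether β to a ketone and racemises by retro-oxa-Michael opening under the strongly acidic conditions of the key step. The wanted 1,2-shift competes with migration of the C2 aryl group and with dehydrogenation, both favoured by the electron-rich aryl ring at C2. The pivalate has to be exchanged later, and the thallium variant is toxic.
- **Comparison:** It is shorter but weak exactly where this target is demanding, namely enantiocontrol. The chosen route fixes C3 by an auxiliary with a predictable model and lets C2 follow thermodynamically.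

**Alternative 3:** 
- **Disconnection and key step:** The lactone O–CH2 bond is cut. A catalytic asymmetric Baeyer–Villiger oxidation (Sc(OTf)3 with a chiral N,N'-dioxide and m-CPBA, or a monooxygenase) inserts oxygen next to one diastereotopic CH2 of cyclobutanone A7 and gives lactone A6.
- **For:** It is catalytic, uses no stoichiometric auxiliary and makes the lactone ring and its C4 centre in one step.
- **Against:** A peracid meets three electron-rich arenes. Differentiation of diastereotopic groups is rarely complete, and because the new centre is remote from C2/C3 the minor diastereomer would be very hard to separate. A7 needs about three steps from a bromide like 14 (allylation, ketene cycloaddition, dechlorination). As in alternative 1, the dihydrobenzofuran must be made anyway.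
- **Comparison:** The step count is about the same as steps 11–16. The chosen route gives up catalysis for an alkylation whose diastereomeric product 22 can be purified, so the stereochemical purity of 24 is secured before the fragment coupling.

Key step: step 10

## Route

Step 1
Reactants: 1 5-bromo-2-hydroxy-3-methoxybenzaldehyde (5-bromo-o-vanillin)
Product: 2 5-bromo-3-methoxy-2-(prop-2-en-1-yloxy)benzaldehyde
Conditions: allyl bromide, K2CO3, DMF, rt
Reagents that add atoms: allyl bromide, C=CCBr
Why: Williamson alkylation of the phenoxide; the allyl ether tolerates base, hydride, boron triflate and dilute acid and can later be removed without acid, which is needed because the benzylic alcohol made in step 6 ionises in acid.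

Step 2
Reactants: 2 5-bromo-3-methoxy-2-(prop-2-en-1-yloxy)benzaldehyde
Product: 3 5-bromo-1-methoxy-3-(2-methoxyethenyl)-2-(prop-2-en-1-yloxy)benzene (E/Z mixture)
Conditions: MeOCH2PPh3Cl, KOt-Bu, THF, 0 °C → rt
Reagents that add atoms: (methoxymethyl)triphenylphosphonium chloride, COC[P+](c1ccccc1)(c1ccccc1)c1ccccc1.[Cl-]
Why: Wittig methoxymethylenation of an aromatic aldehyde; both alkene isomers give the same aldehyde in step 3.

Step 3
Reactants: 3 5-bromo-1-methoxy-3-(2-methoxyethenyl)-2-(prop-2-en-1-yloxy)benzene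
Product: 4 2-[5-bromo-3-methoxy-2-(prop-2-en-1-yloxy)phenyl]acetaldehyde
Conditions: 2 M HCl, THF, 50 °C
Reagents that add atoms: water, O
Why: Acid hydrolysis of the enol ether through the oxocarbenium ion and hemiacetal; the aryl allyl ether and aryl bromide are inert, and the aldehyde should be taken on without storage.

Step 4
Reactants: 4 2-[5-bromo-3-methoxy-2-(prop-2-en-1-yloxy)phenyl]acetaldehyde
Product: 5 2-[5-bromo-3-methoxy-2-(prop-2-en-1-yloxy)phenyl]acetic acid
Conditions: NaClO2, NaH2PO4, 2-methyl-2-butene, t-BuOH/H2O, 0 °C → rt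
Reagents that add atoms: sodium chlorite, [Na+].[O-]Cl=O
Why: Pinnick oxidation; excess trisubstituted alkene traps the hypochlorous acid before it can attack the allyl ether or the electron-rich ring.

Step 5
Reactants: 5 2-[5-bromo-3-methoxy-2-(prop-2-en-1-yloxy)phenyl]acetic acid; 6 (4S)-4-benzyl-1,3-oxazolidin-2-one
Product: 8 (4S)-4-benzyl-3-{2-[5-bromo-3-methoxy-2-(prop-2-en-1-yloxy)phenyl]acetyl}-1,3-oxazolidin-2-one, via mixed pivalic anhydride 7 (not isolated)
Conditions: PivCl, Et3N, THF, −20 °C; then 6, LiCl, −20 °C → rt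
Reagents that add atoms: pivaloyl chloride, CC(C)(C)C(Cl)=O (its acyl group is carried only by intermediate 7)
Why: N-acylation of the oxazolidinone by a mixed anhydride, which is attacked at the unhindered arylacetyl carbonyl; the phenol is masked, so no benzofuranone can form.

Step 6
Reactants: 8 (4S)-4-benzyl-3-{2-[5-bromo-3-methoxy-2-(prop-2-en-1-yloxy)phenyl]acetyl}-1,3-oxazolidin-2-one; 9 4-(benzyloxy)-3-methoxybenzaldehyde (O-benzylvanillin)
Product: 10 syn aldol adduct, (4S)-4-benzyl-3-{(2S,3S)-3-[4-(benzyloxy)-3-methoxyphenyl]-2-[5-bromo-3-methoxy-2-(prop-2-en-1-yloxy)phenyl]-3-hydroxypropanoyl}-1,3-oxazolidin-2-one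
Conditions: Bu2BOTf, i-Pr2NEt, CH2Cl2, −78 → 0 °C; 9, −78 → 0 °C; pH 7 buffer, MeOH, H2O2
Reagents that add atoms: none
Why: Evans boron aldol: the Z-dibutylboron enolate reacts through a Zimmerman–Traxler chair on the face away from the benzyl group of the dipole-opposed (4S)-auxiliary, which sets the α-carbon (2S), the future C3 of the dihydrobenzofuran; the syn carbinol (3S) is incidental because step 10 erases it.

Step 7
Reactants: 10 syn aldol adduct
Product: 11 (1S,2R)-1-[4-(benzyloxy)-3-methoxyphenyl]-2-[5-bromo-3-methoxy-2-(prop-2-en-1-yloxy)phenyl]propane-1,3-diol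
Conditions: LiBH4, MeOH, THF, 0 °C
Reagents that add atoms: none
Why: Reductive cleavage of the N-acyl oxazolidinone at the exocyclic carbonyl gives the primary alcohol and releases the auxiliary; the benzylic stereocentre is not enolised under these conditions (its descriptor changes to R only through the priority change).

Step 8
Reactants: 11 (1S,2R)-diol
Product: 12 (1S,2R)-1-[4-(benzyloxy)-3-methoxyphenyl]-2-[5-bromo-3-methoxy-2-(prop-2-en-1-yloxy)phenyl]-3-{[tri(propan-2-yl)silyl]oxy}propan-1-ol
Conditions: TIPSCl, imidazole, CH2Cl2, 0 °C → rt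
Reagents that add atoms: chlorotri(propan-2-yl)silane, CC(C)[Si](Cl)(C(C)C)C(C)C
Why: The bulky silyl chloride selects the primary over the hindered secondary benzylic hydroxyl; the silyl ether is there to prevent loss of this carbon as formaldehyde from the cation in step 10.

Step 9
Reactants: 12 allyl ether
Product: 13 (1S,2R)-1-[4-(benzyloxy)-3-methoxyphenyl]-2-(5-bromo-2-hydroxy-3-methoxyphenyl)-3-{[tri(propan-2-yl)silyl]oxy}propan-1-ol
Conditions: Pd(PPh3)4 (5 mol %), morpholine, THF, rt
Reagents that add atoms: none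
Why: Tsuji–Trost deallylation: zerovalent palladium ionises the aryl allyl ether and morpholine captures the allyl group; at room temperature this is much faster than oxidative addition to the electron-rich aryl bromide, and no acid is present, so the benzylic alcohol survives.

Step 10
Reactants: 13 (1S,2R)-1-[4-(benzyloxy)-3-methoxyphenyl]-2-(5-bromo-2-hydroxy-3-methoxyphenyl)-3-{[tri(propan-2-yl)silyl]oxy}propan-1-ol
Product: 14 (2S,3R)-2-[4-(benzyloxy)-3-methoxyphenyl]-5-bromo-7-methoxy-3-({[tri(propan-2-yl)silyl]oxy}methyl)-2,3-dihydro-1-benzofuran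
Conditions: camphor-10-sulfonic acid (0.2 equiv), CH2Cl2, 0 °C → rt
Reagents that add atoms: none
Why: The sulfonic acid protonates the benzylic hydroxyl of 13 and water leaves, giving a cation delocalised into the para-benzyloxy ring (a protonated quinone methide), so the configuration of the carbinol carbon is erased. The ortho phenol oxygen then adds to this exocyclic cationic carbon in a 5-exo-trig closure that forms O1–C2 and the dihydrofuran ring. The closest known reaction type is the acid-mediated cyclodehydration of 2-(2-hydroxyaryl)-1-arylpropane-1,3-diol derivatives to phenylcoumarans, the laboratory counterpart of quinone-methide trapping in neolignan biosynthesis. The new stereocentre C2 is controlled by C3: the oxygen adds to the face of the cation anti to the silyloxymethyl group, and because the benzylic C–O bond re-ionises under the same acid, any cis ring returns to the cation and drains to the more stable trans (2S,3R) isomer. C3 is not touched, since it bears no leaving group and its proton is not removed under these mild conditions. The step needs closure to win over loss of the C3 proton (stilbene formation) and over extrusion of the primary carbon; the intramolecular phenol, the non-nucleophilic solvent and the silyl ether on the primary oxygen secure this. The aryl bromide, the benzyl ether and the primary silyl ether are inert to catalytic sulfonic acid in CH2Cl2.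

Step 11
Reactants: 14 5-bromo-dihydrobenzofuran
Product: 16 [(2S,3R)-2-[4-(benzyloxy)-3-methoxyphenyl]-7-methoxy-3-({[tri(propan-2-yl)silyl]oxy}methyl)-2,3-dihydro-1-benzofuran-5-yl]methanol, via 5-carbaldehyde 15 (not isolated)
Conditions: n-BuLi, THF, −78 °C; DMF, −78 → 0 °C; then MeOH, NaBH4, 0 °C
Reagents that add atoms: N,N-dimethylformamide, CN(C)C=O
Why: Bromine–lithium exchange is faster at −78 °C than any deprotonation; the aryllithium is formylated by DMF and the aldehyde released on adding methanol is reduced in the same flask by borohydride.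

Step 12
Reactants: 16 benzylic alcohol
Product: 17 (2S,3R)-2-[4-(benzyloxy)-3-methoxyphenyl]-5-(bromomethyl)-7-methoxy-3-({[tri(propan-2-yl)silyl]oxy}methyl)-2,3-dihydro-1-benzofuran
Conditions: CBr4, PPh3, CH2Cl2, 0 °C
Reagents that add atoms: carbon tetrabromide, BrC(Br)(Br)Br
Why: Appel bromination under neutral conditions, which spares the silyl ether and the acid-labile O1–C2 bond; the para-alkoxybenzyl bromide is used at once.

Step 13
Reactants: 18 4-tert-butoxy-4-oxobutanoic acid; 19 (4R)-4-benzyl-1,3-oxazolidin-2-one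
Product: 21 tert-butyl 4-[(4R)-4-benzyl-2-oxo-1,3-oxazolidin-3-yl]-4-oxobutanoate, via mixed pivalic anhydride 20 (not isolated)
Conditions: PivCl, Et3N, THF, −20 °C; then 19, LiCl, −20 °C → rt
Reagents that add atoms: pivaloyl chloride, CC(C)(C)C(Cl)=O (its acyl group is carried only by intermediate 20)
Why: Mixed-anhydride N-acylation of the oxazolidinone at the less hindered succinyl carbonyl; the tert-butyl ester is inert.

Step 14
Reactants: 21 succinyl imide; 17 benzylic bromide
Product: 22 tert-butyl (3R)-4-[(4R)-4-benzyl-2-oxo-1,3-oxazolidin-3-yl]-3-{[dihydrobenzofuran-5-yl]methyl}-4-oxobutanoate (dihydrobenzofuran unit as in 16)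
Conditions: NaN(SiMe3)2, THF, −78 °C; then 17, −78 → −40 °C
Reagents that add atoms: none
Why: Evans alkylation: the base removes the more acidic imide α-proton to give the chelated Z-sodium enolate, and the benzylic bromide approaches anti to the benzyl group of the (4R)-auxiliary, setting the new centre (3R), the future lactone C4; the diastereomeric product can be purified.

Step 15
Reactants: 22 alkylated imide
Product: 23 tert-butyl (3R)-4-[dihydrobenzofuran-5-yl]-3-(hydroxymethyl)butanoate
Conditions: LiBH4, MeOH, THF, 0 °C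
Reagents that add atoms: none
Why: Chemoselective reductive removal of the auxiliary; the tert-butyl ester is not reduced by LiBH4 at 0 °C, and the stereocentre is untouched.

Step 16
Reactants: 23 hydroxy tert-butyl ester
Product: 24 (4R)-4-{[(2S,3R)-2-[4-(benzyloxy)-3-methoxyphenyl]-7-methoxy-3-({[tri(propan-2-yl)silyl]oxy}methyl)-2,3-dihydro-1-benzofuran-5-yl]methyl}oxolan-2-one
Conditions: p-TsOH·H2O (10 mol %), CH2Cl2, rt
Reagents that add atoms: none
Why: Acid-catalysed 5-exo lactonisation with loss of tert-butanol; the trans dihydrobenzofuran and the primary silyl ether were formed or carried under the same kind of acid in step 10 and should tolerate it.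

Step 17
Reactants: 19 (4R)-4-benzyl-1,3-oxazolidin-2-one
Product: 25 (4R)-4-benzyl-3-(bromoacetyl)-1,3-oxazolidin-2-one
Conditions: n-BuLi, THF, −78 °C; BrCH2COBr, −78 → 0 °C
Reagents that add atoms: bromoacetyl bromide, BrCC(Br)=O
Why: N-acylation of the lithiated oxazolidinone by the acyl bromide, which is far more electrophilic than the alkyl bromide.

Step 18
Reactants: 25 bromoacetyl imide; 26 methyl 4-hydroxy-3-methoxybenzoate (methyl vanillate)
Product: 27 methyl 4-{2-[(4R)-4-benzyl-2-oxo-1,3-oxazolidin-3-yl]-2-oxoethoxy}-3-methoxybenzoate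
Conditions: K2CO3, acetone, rt
Reagents that add atoms: none
Why: Williamson displacement of the activated α-bromo imide by the phenoxide, which is faster than attack at either imide carbonyl; the aryl ester is the latent benzylic bromide.

Step 19
Reactants: 27 aryloxyacetyl imide; 9 4-(benzyloxy)-3-methoxybenzaldehyde
Product: 28 methyl 4-({(2R,3S)-1-[(4R)-4-benzyl-2-oxo-1,3-oxazolidin-3-yl]-3-[4-(benzyloxy)-3-methoxyphenyl]-3-hydroxy-1-oxopropan-2-yl}oxy)-3-methoxybenzoate
Conditions: Bu2BOTf, i-Pr2NEt, CH2Cl2, −78 → 0 °C; 9, −78 → 0 °C; pH 7 buffer, MeOH, H2O2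
Reagents that add atoms: none
Why: Evans syn aldol of an aryloxyacetyl imide: the Z-boron enolate and the (4R)-auxiliary set the aryloxy-bearing carbon (2R) as the target needs; the syn carbinol (3S) corresponds to the threo series and is corrected in step 22.

Step 20
Reactants: 28 aldol adduct
Product: 29 methyl 4-({(1S,2S)-1-[4-(benzyloxy)-3-methoxyphenyl]-1,3-dihydroxypropan-2-yl}oxy)-3-methoxybenzoate (threo)
Conditions: NaBH4, THF/H2O (4:1), 0 °C → rt
Reagents that add atoms: none
Why: Borohydride in aqueous THF reduces the activated imide carbonyl to the primary alcohol and frees the auxiliary, but does not reduce the electron-rich aryl methyl ester.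

Step 21
Reactants: 29 threo diol
Product: 30 methyl 4-({(1S,2S)-1-[4-(benzyloxy)-3-methoxyphenyl]-3-{[tert-butyl(dimethyl)silyl]oxy}-1-hydroxypropan-2-yl}oxy)-3-methoxybenzoate
Conditions: TBSCl, imidazole, CH2Cl2, 0 °C
Reagents that add atoms: tert-butyl(chloro)dimethylsilane, CC(C)(C)[Si](C)(C)Cl
Why: Selective silylation of the primary hydroxyl leaves the secondary benzylic alcohol free for inversion.

Step 22
Reactants: 30 threo secondary alcohol
Product: 31 (1R,2S)-1-[4-(benzyloxy)-3-methoxyphenyl]-3-{[tert-butyl(dimethyl)silyl]oxy}-2-[2-methoxy-4-(methoxycarbonyl)phenoxy]propyl 4-nitrobenzoate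
Conditions: 4-O2NC6H4CO2H, PPh3, DIAD, THF, 0 °C → rt
Reagents that add atoms: 4-nitrobenzoic acid, OC(=O)c1ccc(cc1)[N+](=O)[O-]
Why: Mitsunobu esterification: the carboxylate displaces the oxyphosphonium group with inversion, turning (1S) into (1R) and threo into erythro; the acidic nucleophile is the standard choice for hindered secondary alcohols.

Step 23
Reactants: 31 4-nitrobenzoate
Product: 32 methyl 4-({(1R,2S)-1-[4-(benzyloxy)-3-methoxyphenyl]-3-{[tert-butyl(dimethyl)silyl]oxy}-1-hydroxypropan-2-yl}oxy)-3-methoxybenzoate (erythro)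
Conditions: K2CO3, MeOH, 0 °C
Reagents that add atoms: none
Why: Methanolysis of the activated nitrobenzoate; exchange at the aryl methyl ester is degenerate in methanol and the primary silyl ether is stable to carbonate.

Step 24
Reactants: 32 erythro alcohol
Product: 33 methyl 4-({(1R,2S)-1-[4-(benzyloxy)-3-methoxyphenyl]-1,3-bis{[tert-butyl(dimethyl)silyl]oxy}propan-2-yl}oxy)-3-methoxybenzoate
Conditions: TBSOTf, 2,6-lutidine, CH2Cl2, −78 → 0 °C
Reagents that add atoms: tert-butyldimethylsilyl trifluoromethanesulfonate, CC(C)(C)[Si](C)(C)OS(=O)(=O)C(F)(F)F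
Why: The silyl triflate with a hindered base silylates the secondary benzylic hydroxyl at low temperature before it can ionise; the ether protects it from base in step 27.

Step 25
Reactants: 33 aryl methyl ester
Product: 34 [4-({(1R,2S)-1-[4-(benzyloxy)-3-methoxyphenyl]-1,3-bis{[tert-butyl(dimethyl)silyl]oxy}propan-2-yl}oxy)-3-methoxyphenyl]methanol
Conditions: i-Bu2AlH, CH2Cl2, −78 → 0 °C
Reagents that add atoms: none
Why: Hydride reduction of the aryl ester to the benzylic alcohol; silyl and benzyl ethers are inert.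

Step 26
Reactants: 34 benzylic alcohol
Product: 35 1-(benzyloxy)-4-{(1R,2S)-2-[4-(bromomethyl)-2-methoxyphenoxy]-1,3-bis{[tert-butyl(dimethyl)silyl]oxy}propyl}-2-methoxybenzene
Conditions: CBr4, PPh3, CH2Cl2, 0 °C
Reagents that add atoms: carbon tetrabromide, BrC(Br)(Br)Br
Why: Appel bromination under neutral conditions; the benzylic silyl ether is not touched and the bromide is used directly.

Step 27
Reactants: 24 (4R)-lactone; 35 benzylic bromide
Product: 36 fully protected trans-(3R,4R)-dibenzyl lactone
Conditions: LiN(SiMe3)2, THF, −78 °C; then 35, DMPU, −78 → −30 °C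
Reagents that add atoms: none
Why: Alkylation of the lithium enolate of a 4-substituted oxolan-2-one takes place on the face anti to the C4 substituent, which sets C3 (R) trans to C4; para-alkoxybenzyl bromides are reactive enough at low temperature.

Step 28
Reactants: 36 fully protected lactone
Product: 37 dibenzyl ether triol
Conditions: Bu4NF, AcOH, THF, 0 °C → rt
Reagents that add atoms: none
Why: Fluoride cleaves the two tert-butyldimethylsilyl ethers and the triisopropylsilyl ether; buffering with acetic acid keeps the lactone and its C3 centre intact, and with the phenols still benzylated no quinone methide can form.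

Step 29
Reactants: 37 dibenzyl ether triol
Product: 38 CNP0298853.1
Conditions: H2 (1 atm), 10% Pd/C, EtOAc/MeOH, rt
Reagents that add atoms: none
Why: Hydrogenolysis of the two aryl benzyl ethers under neutral conditions; aryl O-benzyl bonds cleave much faster than the benzylic alcohol or the cyclic benzylic aryl ether, so the reaction is stopped once two equivalents of hydrogen are taken up.

## Compound list

1 | 5-bromo-2-hydroxy-3-methoxybenzaldehyde (5-bromo-o-vanillin) | COc1cc(Br)cc(C=O)c1O | starting material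
2 | 5-bromo-3-methoxy-2-(prop-2-en-1-yloxy)benzaldehyde | COc1cc(Br)cc(C=O)c1OCC=C | intermediate
3 | 5-bromo-1-methoxy-3-(2-methoxyethenyl)-2-(prop-2-en-1-yloxy)benzene, E/Z mixture | COC=Cc1cc(Br)cc(OC)c1OCC=C | intermediate
4 | 2-[5-bromo-3-methoxy-2-(prop-2-en-1-yloxy)phenyl]acetaldehyde | O=CCc1cc(Br)cc(OC)c1OCC=C | intermediate
5 | 2-[5-bromo-3-methoxy-2-(prop-2-en-1-yloxy)phenyl]acetic acid | OC(=O)Cc1cc(Br)cc(OC)c1OCC=C | intermediate
6 | (4S)-4-benzyl-1,3-oxazolidin-2-one | O=C1N[C@@H](Cc2ccccc2)CO1 | starting material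
7 | 2-[5-bromo-3-methoxy-2-(prop-2-en-1-yloxy)phenyl]acetic 2,2-dimethylpropanoic anhydride | CC(C)(C)C(=O)OC(=O)Cc1cc(Br)cc(OC)c1OCC=C | intermediate
8 | (4S)-4-benzyl-3-{2-[5-bromo-3-methoxy-2-(prop-2-en-1-yloxy)phenyl]acetyl}-1,3-oxazolidin-2-one | O=C1OC[C@H](Cc2ccccc2)N1C(=O)Cc1cc(Br)cc(OC)c1OCC=C | intermediate
9 | 4-(benzyloxy)-3-methoxybenzaldehyde (O-benzylvanillin) | COc1cc(C=O)ccc1OCc1ccccc1 | starting material
10 | (4S)-4-benzyl-3-{(2S,3S)-3-[4-(benzyloxy)-3-methoxyphenyl]-2-[5-bromo-3-methoxy-2-(prop-2-en-1-yloxy)phenyl]-3-hydroxypropanoyl}-1,3-oxazolidin-2-one | O=C1OC[C@H](Cc2ccccc2)N1C(=O)[C@@H](c1cc(Br)cc(OC)c1OCC=C)[C@H](O)c1ccc(OCc2ccccc2)c(OC)c1 | intermediate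
11 | (1S,2R)-1-[4-(benzyloxy)-3-methoxyphenyl]-2-[5-bromo-3-methoxy-2-(prop-2-en-1-yloxy)phenyl]propane-1,3-diol | OC[C@@H](c1cc(Br)cc(OC)c1OCC=C)[C@H](O)c1ccc(OCc2ccccc2)c(OC)c1 | intermediate
12 | (1S,2R)-1-[4-(benzyloxy)-3-methoxyphenyl]-2-[5-bromo-3-methoxy-2-(prop-2-en-1-yloxy)phenyl]-3-{[tri(propan-2-yl)silyl]oxy}propan-1-ol | CC(C)[Si](OC[C@@H](c1cc(Br)cc(OC)c1OCC=C)[C@H](O)c1ccc(OCc2ccccc2)c(OC)c1)(C(C)C)C(C)C | intermediate
13 | (1S,2R)-1-[4-(benzyloxy)-3-methoxyphenyl]-2-(5-bromo-2-hydroxy-3-methoxyphenyl)-3-{[tri(propan-2-yl)silyl]oxy}propan-1-ol | CC(C)[Si](OC[C@@H](c1cc(Br)cc(OC)c1O)[C@H](O)c1ccc(OCc2ccccc2)c(OC)c1)(C(C)C)C(C)C | intermediate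
14 | (2S,3R)-2-[4-(benzyloxy)-3-methoxyphenyl]-5-bromo-7-methoxy-3-({[tri(propan-2-yl)silyl]oxy}methyl)-2,3-dihydro-1-benzofuran | Brc1cc(OC)c2c(c1)[C@H](CO[Si](C(C)C)(C(C)C)C(C)C)[C@@H](c1ccc(OCc3ccccc3)c(OC)c1)O2 | intermediate
15 | (2S,3R)-2-[4-(benzyloxy)-3-methoxyphenyl]-7-methoxy-3-({[tri(propan-2-yl)silyl]oxy}methyl)-2,3-dihydro-1-benzofuran-5-carbaldehyde | O=Cc1cc(OC)c2c(c1)[C@H](CO[Si](C(C)C)(C(C)C)C(C)C)[C@@H](c1ccc(OCc3ccccc3)c(OC)c1)O2 | intermediate
16 | [(2S,3R)-2-[4-(benzyloxy)-3-methoxyphenyl]-7-methoxy-3-({[tri(propan-2-yl)silyl]oxy}methyl)-2,3-dihydro-1-benzofuran-5-yl]methanol | OCc1cc(OC)c2c(c1)[C@H](CO[Si](C(C)C)(C(C)C)C(C)C)[C@@H](c1ccc(OCc3ccccc3)c(OC)c1)O2 | intermediate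
17 | (2S,3R)-2-[4-(benzyloxy)-3-methoxyphenyl]-5-(bromomethyl)-7-methoxy-3-({[tri(propan-2-yl)silyl]oxy}methyl)-2,3-dihydro-1-benzofuran | BrCc1cc(OC)c2c(c1)[C@H](CO[Si](C(C)C)(C(C)C)C(C)C)[C@@H](c1ccc(OCc3ccccc3)c(OC)c1)O2 | intermediate
18 | 4-tert-butoxy-4-oxobutanoic acid (mono-tert-butyl succinate) | CC(C)(C)OC(=O)CCC(O)=O | starting material
19 | (4R)-4-benzyl-1,3-oxazolidin-2-one | O=C1N[C@H](Cc2ccccc2)CO1 | starting material
20 | 4-tert-butoxy-4-oxobutanoic 2,2-dimethylpropanoic anhydride | CC(C)(C)OC(=O)CCC(=O)OC(=O)C(C)(C)C | intermediate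
21 | tert-butyl 4-[(4R)-4-benzyl-2-oxo-1,3-oxazolidin-3-yl]-4-oxobutanoate | CC(C)(C)OC(=O)CCC(=O)N1[C@H](Cc2ccccc2)COC1=O | intermediate
22 | tert-butyl (3R)-4-[(4R)-4-benzyl-2-oxo-1,3-oxazolidin-3-yl]-3-{[(2S,3R)-2-[4-(benzyloxy)-3-methoxyphenyl]-7-methoxy-3-({[tri(propan-2-yl)silyl]oxy}methyl)-2,3-dihydro-1-benzofuran-5-yl]methyl}-4-oxobutanoate | CC(C)(C)OC(=O)C[C@@H](Cc1cc(OC)c2c(c1)[C@H](CO[Si](C(C)C)(C(C)C)C(C)C)[C@@H](c1ccc(OCc3ccccc3)c(OC)c1)O2)C(=O)N1[C@H](Cc2ccccc2)COC1=O | intermediate
23 | tert-butyl (3R)-4-[(2S,3R)-2-[4-(benzyloxy)-3-methoxyphenyl]-7-methoxy-3-({[tri(propan-2-yl)silyl]oxy}methyl)-2,3-dihydro-1-benzofuran-5-yl]-3-(hydroxymethyl)butanoate | CC(C)(C)OC(=O)C[C@@H](Cc1cc(OC)c2c(c1)[C@H](CO[Si](C(C)C)(C(C)C)C(C)C)[C@@H](c1ccc(OCc3ccccc3)c(OC)c1)O2)CO | intermediate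
24 | (4R)-4-{[(2S,3R)-2-[4-(benzyloxy)-3-methoxyphenyl]-7-methoxy-3-({[tri(propan-2-yl)silyl]oxy}methyl)-2,3-dihydro-1-benzofuran-5-yl]methyl}oxolan-2-one | O=C1C[C@@H](Cc2cc(OC)c3c(c2)[C@H](CO[Si](C(C)C)(C(C)C)C(C)C)[C@@H](c2ccc(OCc4ccccc4)c(OC)c2)O3)CO1 | intermediate
25 | (4R)-4-benzyl-3-(bromoacetyl)-1,3-oxazolidin-2-one | BrCC(=O)N1[C@H](Cc2ccccc2)COC1=O | intermediate
26 | methyl 4-hydroxy-3-methoxybenzoate (methyl vanillate) | COC(=O)c1ccc(O)c(OC)c1 | starting material
27 | methyl 4-{2-[(4R)-4-benzyl-2-oxo-1,3-oxazolidin-3-yl]-2-oxoethoxy}-3-methoxybenzoate | COC(=O)c1ccc(OCC(=O)N2[C@H](Cc3ccccc3)COC2=O)c(OC)c1 | intermediate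
28 | methyl 4-({(2R,3S)-1-[(4R)-4-benzyl-2-oxo-1,3-oxazolidin-3-yl]-3-[4-(benzyloxy)-3-methoxyphenyl]-3-hydroxy-1-oxopropan-2-yl}oxy)-3-methoxybenzoate | O=C1OC[C@@H](Cc2ccccc2)N1C(=O)[C@H](Oc1ccc(C(=O)OC)cc1OC)[C@@H](O)c1ccc(OCc2ccccc2)c(OC)c1 | intermediate
29 | methyl 4-({(1S,2S)-1-[4-(benzyloxy)-3-methoxyphenyl]-1,3-dihydroxypropan-2-yl}oxy)-3-methoxybenzoate (threo) | OC[C@H](Oc1ccc(C(=O)OC)cc1OC)[C@@H](O)c1ccc(OCc2ccccc2)c(OC)c1 | intermediate
30 | methyl 4-({(1S,2S)-1-[4-(benzyloxy)-3-methoxyphenyl]-3-{[tert-butyl(dimethyl)silyl]oxy}-1-hydroxypropan-2-yl}oxy)-3-methoxybenzoate | CC(C)(C)[Si](C)(C)OC[C@H](Oc1ccc(C(=O)OC)cc1OC)[C@@H](O)c1ccc(OCc2ccccc2)c(OC)c1 | intermediate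
31 | (1R,2S)-1-[4-(benzyloxy)-3-methoxyphenyl]-3-{[tert-butyl(dimethyl)silyl]oxy}-2-[2-methoxy-4-(methoxycarbonyl)phenoxy]propyl 4-nitrobenzoate | CC(C)(C)[Si](C)(C)OC[C@H](Oc1ccc(C(=O)OC)cc1OC)[C@H](OC(=O)c1ccc(cc1)[N+](=O)[O-])c1ccc(OCc2ccccc2)c(OC)c1 | intermediate
32 | methyl 4-({(1R,2S)-1-[4-(benzyloxy)-3-methoxyphenyl]-3-{[tert-butyl(dimethyl)silyl]oxy}-1-hydroxypropan-2-yl}oxy)-3-methoxybenzoate (erythro) | CC(C)(C)[Si](C)(C)OC[C@H](Oc1ccc(C(=O)OC)cc1OC)[C@H](O)c1ccc(OCc2ccccc2)c(OC)c1 | intermediate
33 | methyl 4-({(1R,2S)-1-[4-(benzyloxy)-3-methoxyphenyl]-1,3-bis{[tert-butyl(dimethyl)silyl]oxy}propan-2-yl}oxy)-3-methoxybenzoate | CC(C)(C)[Si](C)(C)OC[C@H](Oc1ccc(C(=O)OC)cc1OC)[C@H](O[Si](C)(C)C(C)(C)C)c1ccc(OCc2ccccc2)c(OC)c1 | intermediate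
34 | [4-({(1R,2S)-1-[4-(benzyloxy)-3-methoxyphenyl]-1,3-bis{[tert-butyl(dimethyl)silyl]oxy}propan-2-yl}oxy)-3-methoxyphenyl]methanol | CC(C)(C)[Si](C)(C)OC[C@H](Oc1ccc(CO)cc1OC)[C@H](O[Si](C)(C)C(C)(C)C)c1ccc(OCc2ccccc2)c(OC)c1 | intermediate
35 | 1-(benzyloxy)-4-{(1R,2S)-2-[4-(bromomethyl)-2-methoxyphenoxy]-1,3-bis{[tert-butyl(dimethyl)silyl]oxy}propyl}-2-methoxybenzene | CC(C)(C)[Si](C)(C)OC[C@H](Oc1ccc(CBr)cc1OC)[C@H](O[Si](C)(C)C(C)(C)C)c1ccc(OCc2ccccc2)c(OC)c1 | intermediate
36 | (3R,4R)-3-{[4-({(1R,2S)-1-[4-(benzyloxy)-3-methoxyphenyl]-1,3-bis{[tert-butyl(dimethyl)silyl]oxy}propan-2-yl}oxy)-3-methoxyphenyl]methyl}-4-{[(2S,3R)-2-[4-(benzyloxy)-3-methoxyphenyl]-7-methoxy-3-({[tri(propan-2-yl)silyl]oxy}methyl)-2,3-dihydro-1-benzofuran-5-yl]methyl}oxolan-2-one | COc1cc([C@@H](O[Si](C)(C)C(C)(C)C)[C@H](CO[Si](C)(C)C(C)(C)C)Oc2ccc(C[C@H]3C(=O)OC[C@@H]3Cc3cc(OC)c4c(c3)[C@H](CO[Si](C(C)C)(C(C)C)C(C)C)[C@@H](c3ccc(OCc5ccccc5)c(OC)c3)O4)cc2OC)ccc1OCc1ccccc1 | intermediate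
37 | (3R,4R)-3-{[4-({(1R,2S)-1-[4-(benzyloxy)-3-methoxyphenyl]-1,3-dihydroxypropan-2-yl}oxy)-3-methoxyphenyl]methyl}-4-{[(2S,3R)-2-[4-(benzyloxy)-3-methoxyphenyl]-3-(hydroxymethyl)-7-methoxy-2,3-dihydro-1-benzofuran-5-yl]methyl}oxolan-2-one | COc1cc([C@@H](O)[C@H](CO)Oc2ccc(C[C@H]3C(=O)OC[C@@H]3Cc3cc(OC)c4c(c3)[C@H](CO)[C@@H](c3ccc(OCc5ccccc5)c(OC)c3)O4)cc2OC)ccc1OCc1ccccc1 | intermediate
38 | CNP0298853.1, (3R,4R)-3-{[4-({(1R,2S)-1,3-dihydroxy-1-(4-hydroxy-3-methoxyphenyl)propan-2-yl}oxy)-3-methoxyphenyl]methyl}-4-{[(2S,3R)-2-(4-hydroxy-3-methoxyphenyl)-3-(hydroxymethyl)-7-methoxy-2,3-dihydro-1-benzofuran-5-yl]methyl}oxolan-2-one | COc1cc([C@@H](O)[C@H](CO)Oc2ccc(C[C@H]3C(=O)OC[C@@H]3Cc3cc(OC)c4c(c3)[C@H](CO)[C@@H](c3ccc(O)c(OC)c3)O4)cc2OC)ccc1O | target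

## Step count and least certain steps

Total step count: 29 steps. Longest linear sequence: 18 steps (steps 1–12, 14–16 and 27–29). The aryl glycerol ether branch (steps 17–26) and the succinyl imide (step 13) are side branches.

**Step 10 (key step).**
- What may go wrong: the benzylic cation may lose the C3 proton to give a stilbene instead of closing, and re-protonation of that alkene would erode the C3 configuration. Equilibration of a kinetically formed cis ring to trans may be incomplete. Acid may strip the primary silyl ether, after which the primary carbon can be extruded as formaldehyde.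
- Fallback: a stereospecific double inversion in place of the cationic closure, setting out from 12. Mitsunobu esterification of the carbinol with 4-nitrobenzoic acid gives the inverted (1R,2R)-4-nitrobenzoate F1. Methanolysis gives the (1R,2R)-alcohol F2. Deallylation with Pd(PPh3)4 and morpholine gives the (1R,2R)-phenol F3. Intramolecular Mitsunobu etherification (PPh3, DIAD) then displaces the activated carbinol by the phenol with inversion and returns to the route at 14.

**Step 22.**
- What may go wrong: the oxyphosphonium intermediate sits on a para-alkoxybenzylic carbon and may ionise instead of being displaced, causing partial loss of stereochemical fidelity at the carbinol (erythro/threo mixtures) or elimination.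
- Fallback: oxidation and reagent-controlled reduction, setting out from 30. Dess–Martin periodinane gives the (2S)-α-aryloxy ketone F4 under non-basic conditions that should not epimerise the adjacent centre. Reduction with (R)-2-methyl-CBS-oxazaborolidine and BH3·SMe2 treats the aryl group as the large substituent and delivers the (1R)-carbinol, returning to the route at 32. Chelation of the ketone and aryloxy oxygens points the same way.

**Step 27.**
- What may go wrong: alkylation of the lactone enolate by the large bromide 35 may be slow, so that ionisation and self-condensation of the electron-rich benzylic bromide compete. Proton exchange between product and enolate could then lead to a second alkylation.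
- Fallback: aldol, dehydration and conjugate reduction, setting out from 34 and 24. MnO2 oxidises 34 to the aldehyde F5. Addition of the lithium enolate of 24 gives the aldol adduct F6 as carbinol epimers. MsCl/Et3N gives the mesylate F7, and DBU eliminates it to the (E)-benzylidene lactone F8. Conjugate reduction with NiCl2·6H2O/NaBH4, followed by base equilibration of C3 to the more stable trans isomer, returns to the route at 36.

**Step 29.**
- What may go wrong: hydrogenolysis may go too far once the phenols are free, cleaving the benzylic C–OH bond of the glycerol unit or the O1–C2 bond of the dihydrobenzofuran.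
- Fallback: reverse the order of the last two steps, setting out from 36. Hydrogenolysis (H2, Pd/C, EtOAc) with all three alcohols still silylated gives the bis-phenol tris-silyl ether F9, in which the benzylic oxygen is a bulky silyl ether and less prone to cleavage. HF·pyridine in THF/pyridine then removes the silyl groups under non-basic conditions and returns to the route at 38.

## Further compounds

F1 | step 10 | (1R,2R)-1-[4-(benzyloxy)-3-methoxyphenyl]-2-[5-bromo-3-methoxy-2-(prop-2-en-1-yloxy)phenyl]-3-{[tri(propan-2-yl)silyl]oxy}propyl 4-nitrobenzoate | CC(C)[Si](OC[C@@H](c1cc(Br)cc(OC)c1OCC=C)[C@@H](OC(=O)c1ccc(cc1)[N+](=O)[O-])c1ccc(OCc2ccccc2)c(OC)c1)(C(C)C)C(C)C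
F2 | step 10 | (1R,2R)-1-[4-(benzyloxy)-3-methoxyphenyl]-2-[5-bromo-3-methoxy-2-(prop-2-en-1-yloxy)phenyl]-3-{[tri(propan-2-yl)silyl]oxy}propan-1-ol | CC(C)[Si](OC[C@@H](c1cc(Br)cc(OC)c1OCC=C)[C@@H](O)c1ccc(OCc2ccccc2)c(OC)c1)(C(C)C)C(C)C
F3 | step 10 | (1R,2R)-1-[4-(benzyloxy)-3-methoxyphenyl]-2-(5-bromo-2-hydroxy-3-methoxyphenyl)-3-{[tri(propan-2-yl)silyl]oxy}propan-1-ol | CC(C)[Si](OC[C@@H](c1cc(Br)cc(OC)c1O)[C@@H](O)c1ccc(OCc2ccccc2)c(OC)c1)(C(C)C)C(C)C
F4 | step 22 | methyl 4-({(2S)-1-[4-(benzyloxy)-3-methoxyphenyl]-3-{[tert-butyl(dimethyl)silyl]oxy}-1-oxopropan-2-yl}oxy)-3-methoxybenzoate | CC(C)(C)[Si](C)(C)OC[C@H](Oc1ccc(C(=O)OC)cc1OC)C(=O)c1ccc(OCc2ccccc2)c(OC)c1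
F5 | step 27 | 4-({(1R,2S)-1-[4-(benzyloxy)-3-methoxyphenyl]-1,3-bis{[tert-butyl(dimethyl)silyl]oxy}propan-2-yl}oxy)-3-methoxybenzaldehyde | CC(C)(C)[Si](C)(C)OC[C@H](Oc1ccc(C=O)cc1OC)[C@H](O[Si](C)(C)C(C)(C)C)c1ccc(OCc2ccccc2)c(OC)c1
F6 | step 27 | aldol adduct of the enolate of 24 with F5: 36 bearing a hydroxyl group on the benzylic carbon attached to lactone C3, trans at the lactone, both carbinol epimers | COc1cc([C@@H](O[Si](C)(C)C(C)(C)C)[C@H](CO[Si](C)(C)C(C)(C)C)Oc2ccc(C(O)[C@H]3C(=O)OC[C@@H]3Cc3cc(OC)c4c(c3)[C@H](CO[Si](C(C)C)(C(C)C)C(C)C)[C@@H](c3ccc(OCc5ccccc5)c(OC)c3)O4)cc2OC)ccc1OCc1ccccc1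
F7 | step 27 | methanesulfonate of F6 | COc1cc([C@@H](O[Si](C)(C)C(C)(C)C)[C@H](CO[Si](C)(C)C(C)(C)C)Oc2ccc(C(OS(C)(=O)=O)[C@H]3C(=O)OC[C@@H]3Cc3cc(OC)c4c(c3)[C@H](CO[Si](C(C)C)(C(C)C)C(C)C)[C@@H](c3ccc(OCc5ccccc5)c(OC)c3)O4)cc2OC)ccc1OCc1ccccc1
F8 | step 27 | (E)-3-benzylidene lactone: 36 with an exocyclic C=C bond between lactone C3 and the benzylic carbon | COc1cc([C@@H](O[Si](C)(C)C(C)(C)C)[C@H](CO[Si](C)(C)C(C)(C)C)Oc2ccc(/C=C3/C(=O)OC[C@@H]3Cc3cc(OC)c4c(c3)[C@H](CO[Si](C(C)C)(C(C)C)C(C)C)[C@@H](c3ccc(OCc5ccccc5)c(OC)c3)O4)cc2OC)ccc1OCc1ccccc1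
F9 | step 29 | bis-phenol tris-silyl ether: 36 with both benzyl ethers replaced by free phenols | COc1cc([C@@H](O[Si](C)(C)C(C)(C)C)[C@H](CO[Si](C)(C)C(C)(C)C)Oc2ccc(C[C@H]3C(=O)OC[C@@H]3Cc3cc(OC)c4c(c3)[C@H](CO[Si](C(C)C)(C(C)C)C(C)C)[C@@H](c3ccc(O)c(OC)c3)O4)cc2OC)ccc1O
A1 | alternative 1 | all-trans 3-benzyl-4-(2-aryl-1,3-dithian-2-yl)-5-menthyloxy lactone | COc1cc([C@@H](O[Si](C)(C)C(C)(C)C)[C@H](CO[Si](C)(C)C(C)(C)C)Oc2ccc(C[C@H]3C(=O)O[C@@H](O[C@@H]4C[C@H](C)CC[C@H]4C(C)C)[C@@H]3C3(SCCCS3)c3cc(OC)c4c(c3)[C@H](CO[Si](C)(C)C(C)(C)C)[C@@H](c3ccc(OCc5ccccc5)c(OC)c3)O4)cc2OC)ccc1OCc1ccccc1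
A2 | alternative 1 | 2-[(2S,3R)-2-[4-(benzyloxy)-3-methoxyphenyl]-3-({[tert-butyl(dimethyl)silyl]oxy}methyl)-7-methoxy-2,3-dihydro-1-benzofuran-5-yl]-1,3-dithiane | C1CSC(SC1)c1cc(OC)c2c(c1)[C@H](CO[Si](C)(C)C(C)(C)C)[C@@H](c1ccc(OCc3ccccc3)c(OC)c1)O2
A3 | alternative 1 | (5R)-5-(menthyloxy)furan-2(5H)-one | O=C1C=C[C@H](O[C@@H]2C[C@H](C)CC[C@H]2C(C)C)O1
A4 | alternative 2 | methyl trans-5-bromo-7-methoxy-2-(3-methoxy-4-pivaloyloxyphenyl)-2,3-dihydrobenzofuran-3-carboxylate | Brc1cc(OC)c2c(c1)[C@H](C(=O)OC)[C@@H](c1ccc(OC(=O)C(C)(C)C)c(OC)c1)O2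
A5 | alternative 2 | (2S)-6-bromo-8-methoxy-2-(3-methoxy-4-pivaloyloxyphenyl)chroman-4-one | O=C1C[C@@H](c2ccc(OC(=O)C(C)(C)C)c(OC)c2)Oc2c(OC)cc(Br)cc12
A6 | alternative 3 | (R)-4-(dihydrobenzofuran-5-ylmethyl)dihydrofuran-2(3H)-one, protected | O=C1C[C@@H](Cc2cc(OC)c3c(c2)[C@H](CO[Si](C)(C)C(C)(C)C)[C@@H](c2ccc(OCc4ccccc4)c(OC)c2)O3)CO1
A7 | alternative 3 | 3-{[(2S,3R)-2-[4-(benzyloxy)-3-methoxyphenyl]-3-({[tert-butyl(dimethyl)silyl]oxy}methyl)-7-methoxy-2,3-dihydro-1-benzofuran-5-yl]methyl}cyclobutan-1-one | O=C1CC(Cc2cc(OC)c3c(c2)[C@H](CO[Si](C)(C)C(C)(C)C)[C@@H](c2ccc(OCc4ccccc4)c(OC)c2)O3)C1
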